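**Retrosynthetic overview**

1. Numbering: C1 (OCH2), O2, C3, C4, C4a, C5, C6 (C=O), C7, C8, C8a. Ring A is C4a-C5-C6-C7-C8-C8a and ring B is C1-O2-C3-C4-C4a-C8a. The plan rests on the diene C3=C4-C4a=C5 that crosses the ring fusion: its inner atoms C4 and C4a are read as a former ethynyl group on C8a, and its outer atoms C3 and C5 as former alkene carbons.
2. Cutting C3=C4 and C4a=C5 opens rings A and B together to an acyclic dienyne (vinyl ketone at C6, ethynyl on C8a, 2-alkoxydiene at O2-C3). In the forward sense both rings form in one flask by a ruthenium dienyne metathesis cascade, after C7, C8 and C8a are already set.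
3. The 2-alkoxydiene comes from a C1-O crotonate by titanium methylenation. Titanium methylidene also consumes ketones and alkynes, so C6 is held as a silylated allylic carbinol and the alkyne as a 1,1-dibromoalkene until that step is over.
4. C8 and C8a come from an Evans syn aldol of a 3-(PMB-oxy)propanoyl imide, whose acyl carbon becomes C4a. C7 comes from (R)-lactic acid: its dioxolanone enolate adds to acrolein, which delivers C6, C5 and the sacrificial =CH2.
5. Endgame: acetonide hydrolysis, acylation of the secondary C8-OH with silyl-protected orsellinoyl chloride, and fluoride deprotection.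

Key step: step 20

Assumption: the C6 carbinol centre made in step 2 is carried as a mixture of epimers, because oxidation in step 19 erases it; SMILES leave C6 undefined up to that point.

**Route**

Step 1
Reactants: 1 (R)-lactic acid; 2 pivalaldehyde
Product: 3 (2R,5R)-2-tert-butyl-5-methyl-1,3-dioxolan-4-one (cis isomer)
Conditions: p-TsOH·H2O (cat.), H2SO4 (cat.), pentane, reflux, Dean-Stark; crystallisation at -78 °C
Reagents that add atoms: none
Why: Acid-catalysed acetalisation with azeotropic water removal, in which the new acetal centre settles cis to the methyl group under thermodynamic control and the cis isomer is enriched by cold crystallisation.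

Step 2
Reactants: 3 (2R,5R)-2-tert-butyl-5-methyl-1,3-dioxolan-4-one; 4 acrolein
Product: 7 (2R,5S)-2-tert-butyl-5-[1-(tert-butyldimethylsilyloxy)prop-2-enyl]-5-methyl-1,3-dioxolan-4-one (both C6 epimers), via lithium enolate 5 (not isolated), via lithium aldolate 6 (not isolated)
Conditions: LiN(iPr)2, THF, -78 °C; 4, -78 °C; TBSOTf, -78 to -20 °C
Reagents that add atoms: tert-butyldimethylsilyl triflate, CC(C)(C)[Si](C)(C)OS(=O)(=O)C(F)(F)F; lithium diisopropylamide, [Li+].CC(C)[N-]C(C)C (lithium stays only in 5 and 6)
Why: Aldol addition under self-regeneration of the stereocentre with in situ O-silylation, in which acrolein adds 1,2 to the planar enolate on the face opposite the tert-butyl group and so fixes C7 with net retention, while C6 forms without control and is erased later.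

Step 3
Reactants: 7 silylated dioxolanone
Product: 8 (2R)-3-(tert-butyldimethylsilyloxy)-2-methylpent-4-ene-1,2-diol (C8 = CH2OH, free O7-H)
Conditions: LiAlH4, Et2O, 0 °C; aqueous work-up
Reagents that add atoms: none
Why: In this LiAlH4 reduction of the acylal-type lactone the hemiacetal collapses and both carbonyl fragments are reduced, which frees C8 as a primary alcohol and O7 as a tertiary alcohol without touching C7.

Step 4
Reactants: 8 diol
Product: 9 (2S)-3-(tert-butyldimethylsilyloxy)-2-hydroxy-2-methylpent-4-enal
Conditions: SO3·pyridine, DMSO, Et3N, CH2Cl2, 0 °C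
Reagents that add atoms: none
Why: Parikh-Doering oxidation takes only the primary alcohol to the aldehyde, does not cleave the 1,2-diol, and cannot epimerise the quaternary C7.

Step 5
Reactants: 9 hydroxy aldehyde
Product: 10 (2S)-3-(tert-butyldimethylsilyloxy)-2-methyl-2-(triethylsilyloxy)pent-4-enal
Conditions: TESOTf, 2,6-lutidine, CH2Cl2, -78 to 0 °C
Reagents that add atoms: triethylsilyl triflate, CC[Si](CC)(CC)OS(=O)(=O)C(F)(F)F
Why: Silyl triflate silylation handles the hindered tertiary alcohol, and the aldehyde has no alpha hydrogen, so no enol silane can form.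

Step 6
Reactants: 11 propane-1,3-diol; 12 4-methoxybenzyl chloride
Product: 13 3-(4-methoxybenzyloxy)propan-1-ol
Conditions: NaH, 11 (3 equiv), THF/DMF, 0 °C; 12, Bu4NI (cat.), rt
Reagents that add atoms: none
Why: Williamson ether synthesis, with the excess of diol favouring the mono-ether.

Step 7
Reactants: 13 mono-PMB ether
Product: 14 3-(4-methoxybenzyloxy)propanoic acid
Conditions: TEMPO (cat.), PhI(OAc)2, MeCN/H2O, rt
Reagents that add atoms: water, O
Why: In this oxoammonium-mediated oxidation the aldehyde hydrate is oxidised on to the acid in aqueous medium, and the PMB ether tolerates the conditions.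

Step 8
Reactants: 14 acid; 15 (R)-4-benzyl-2-oxazolidinone
Product: 17 (R)-4-benzyl-3-[3-(4-methoxybenzyloxy)propanoyl]oxazolidin-2-one, via mixed pivalic anhydride 16 (not isolated)
Conditions: PivCl, Et3N, THF, -20 °C; then LiCl, 15, rt
Reagents that add atoms: pivaloyl chloride, CC(C)(C)C(=O)Cl (atoms stay only in 16)
Why: N-acylation through a mixed anhydride, in which the lithium-activated oxazolidinone attacks the less hindered carbonyl.

Step 9
Reactants: 17 imide; 10 aldehyde
Product: 19 (4R)-4-benzyl-3-[(2R,3R,4R)-5-(tert-butyldimethylsilyloxy)-3-hydroxy-2-(4-methoxybenzyloxymethyl)-4-methyl-4-(triethylsilyloxy)hept-6-enoyl]oxazolidin-2-one, via Z-boron enolate 18 (not isolated)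
Conditions: Bu2BOTf, Et3N, CH2Cl2, -78 to 0 °C; 10, -78 °C to rt; pH 7 buffer, MeOH, H2O2, 0 °C
Reagents that add atoms: dibutylboron triflate, CCCCB(CCCC)OS(=O)(=O)C(F)(F)F (boron stays only in 18)
Why: Evans syn aldol, in which the covalent Z-boron enolate (too weakly basic to expel the beta-alkoxide) reacts through a chair transition state on the face left open by the benzyl group of the (R)-auxiliary, setting C8a and C8 as in the target with CH2OPMB syn to OH and overriding any bias of the non-enolisable aldehyde.

Step 10
Reactants: 19 aldol adduct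
Product: 20 O7/O8 acetonide of the imide (C6-OTBS and C1-OPMB retained; C7, C8, C8a as in the target)
Conditions: Me2C(OMe)2, CSA (cat.), CH2Cl2, rt
Reagents that add atoms: 2,2-dimethoxypropane, COC(C)(C)OC
Why: In this acid-catalysed transketalisation the C8 hydroxyl is captured first and the oxocarbenium ion is closed by O7 with loss of the most acid-labile silyl group (TES), so O7 does not compete for the imide carbonyl and the hindered TBS ether and the PMB ether persist.

Step 11
Reactants: 20 acetonide imide
Product: 21 primary alcohol (C4a = CH2OH) with C1-OPMB, O7/O8 acetonide and C6-OTBS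
Conditions: LiBH4, MeOH (1 equiv), Et2O, 0 °C
Reagents that add atoms: none
Why: Reductive removal of the auxiliary, for which the exocyclic imide carbonyl is the only reducible group and O8 is blocked, so retro-aldol cleavage is excluded.

Step 12
Reactants: 21 alcohol
Product: 22 aldehyde (C4a = CHO)
Conditions: Dess-Martin periodinane, pyridine, CH2Cl2, 0 °C to rt
Reagents that add atoms: none
Why: Buffered Dess-Martin oxidation avoids both epimerisation at C8a and beta-elimination of the alkoxy groups.

Step 13
Reactants: 22 aldehyde
Product: 23 1,1-dibromoalkene (C8a-CH=CBr2) with C1-OPMB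
Conditions: CBr4, PPh3, 2,6-lutidine, CH2Cl2, 0 °C
Reagents that add atoms: carbon tetrabromide, BrC(Br)(Br)Br
Why: Ramirez dibromoolefination (first stage of the Corey-Fuchs sequence) is essentially neutral, keeps C8a intact, and stores C4a/C4 as a latent alkyne.

Step 14
Reactants: 23 PMB ether
Product: 24 primary alcohol (free C1-OH) with dibromoalkene, acetonide and C6-OTBS
Conditions: DDQ, CH2Cl2/pH 7 buffer, 0 °C
Reagents that add atoms: none
Why: Oxidative PMB cleavage by hydride abstraction from the electron-rich benzyl position leaves the silyl ether, acetonide, alkene and dibromoalkene untouched.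

Step 15
Reactants: 24 alcohol; 25 (E)-crotonyl chloride
Product: 26 C1-O (E)-crotonate
Conditions: 25, pyridine, CH2Cl2, 0 °C
Reagents that add atoms: none
Why: O-acylation of an unhindered primary alcohol, with pyridine chosen over a trialkylamine to avoid vinylketene formation and alkene deconjugation.

Step 16
Reactants: 26 crotonate
Product: 27 2-alkoxydiene C1-O-C3(=CH2)-CH=CH-CH3 (E), with dibromoalkene and C6-OTBS retained
Conditions: Cp2TiMe2 (3 equiv), toluene, 75 °C, dark; filtration through basic Al2O3
Reagents that add atoms: dimethyltitanocene, [CH3-].[CH3-].[Ti+4].c1cc[cH-]c1.c1cc[cH-]c1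
Why: Petasis methylenation converts alpha,beta-unsaturated esters to 2-alkoxydienes without moving the alkene, and here the ester is the only group able to trap the titanium methylidene, because the ketone and the alkyne are masked as silyl ether and dibromoalkene.

Step 17
Reactants: 27 dibromoalkene
Product: 29 terminal alkyne (C8a-C≡CH) with 2-alkoxydiene and C6-OTBS, via lithium acetylide 28 (not isolated)
Conditions: n-BuLi (2.2 equiv), THF, -78 °C; H2O
Reagents that add atoms: n-butyllithium, [Li]CCCC (lithium stays only in 28)
Why: In this second stage of the Corey-Fuchs sequence, bromine-lithium exchange, Fritsch-Buttenberg-Wiechell 1,2-shift and deprotonation give the acetylide, and the strongly basic, acid-free medium suits the enol ether.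

Step 18
Reactants: 29 silyl ether
Product: 30 allylic alcohol (free C6-OH, both epimers)
Conditions: Bu4NF, THF, 0 °C to rt
Reagents that add atoms: none
Why: Fluoride desilylation proceeds under non-acidic conditions that the 2-alkoxydiene, acetonide and terminal alkyne tolerate.

Step 19
Reactants: 30 allylic alcohol
Product: 31 dienyne precursor: vinyl ketone at C6, O7/O8 acetonide, C8a-ethynyl, C1-O-2-alkoxydiene
Conditions: Dess-Martin periodinane, pyridine, CH2Cl2, 0 °C; used at once in dilute solution
Reagents that add atoms: none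
Why: Pyridine-buffered Dess-Martin oxidation merges both C6 epimers into one ketone without acid, and immediate dilution prevents the electron-rich diene and the enone from combining intermolecularly.

Step 20
Reactants: 31 dienyne precursor
Product: 32 acetonide of the bicyclic core diol (rings A and B closed; C3=C4-C4a=C5-C6=O)
Conditions: second-generation Hoveyda-Grubbs catalyst RuCl2(SIMes)(=CH-C6H4-2-OiPr) (10 mol %, two portions), ethylene (1 atm), toluene (0.002 M), 60 °C; then Ar purge, 80 °C
Reagents that add atoms: none
Why: Proposed new method: the ruthenium methylidene formed on initiation adds to the terminal alkyne with ruthenium on C4, and the resulting vinyl carbene Ru=C4H-C4a(=CH2) undergoes [2+2]/retro-[2+2] with the CH2=C3 bond of the 2-alkoxydiene, so that C3=C4 forms, oxygen and propenyl stay on C3 and Ru=CH2 rather than a heteroatom-stabilised carbene is released; the remaining C4a=CH2 then ring-closes with the vinyl ketone to C4a=C5 with loss of ethylene, and the other order of events (a C5 alkylidene adding to C4a, then closure on the enol ether) ends at the same bicycle. The closest known reaction types are tandem dienyne ring-closing metathesis to fused bicyclic 1,3-dienes, enol ether-olefin ring-closing metathesis and enone ring-closing metathesis with phosphine-free ruthenium catalysts, whereas their union in one substrate has not been shown. Ring B closes as a six-membered ring by carbene-alkene metathesis at the 1,1-disubstituted enol ether, and ring A closes as a six-membered ring in the exo sense relative to the alkyne, that is with bond formation at the internal carbon C4a while C4 stays outside ring A. No stereocentre is created, C7, C8 and C8a are carried unchanged, and the dioxolane holds the C6 acyl group and the C8a side chain cis to each other, which brings the reacting ends together. The step needs reaction at the alkyne and the two =CH2 termini in preference to the internal E-propenyl alkene, which is secured by the poorer accessibility of that 1,2-disubstituted alkene, by the kinetic advantage of two six-membered closures at high dilution, and by the inertness of the conjugated push-pull trienone product towards further metathesis.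

Step 21
Reactants: 32 bicyclic acetonide
Product: 33 bicyclic core diol (C7-OH tertiary, C8-OH secondary)
Conditions: TFA/H2O (9:1), CH2Cl2, 0 °C
Reagents that add atoms: none
Why: In this acid hydrolysis of the acetonide the ring B enol ether is a doubly vinylogous ester whose hydration is reversible, so it should survive brief cold aqueous acid.

Step 22
Reactants: 34 orsellinic acid
Product: 35 tert-butyldimethylsilyl 2,4-bis(tert-butyldimethylsilyloxy)-6-methylbenzoate
Conditions: TBSCl (3.5 equiv), imidazole, DMF, rt to 40 °C
Reagents that add atoms: tert-butyldimethylsilyl chloride, CC(C)(C)[Si](C)(C)Cl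
Why: Exhaustive silylation masks both phenols and turns the acid into a silyl ester ready for neutral activation.

Step 23
Reactants: 35 tris-silyl orsellinate; 33 core diol
Product: 37 C8-O 2,4-bis(tert-butyldimethylsilyloxy)-6-methylbenzoate of the core with free C7-OH, via acid chloride 36 (not isolated)
Conditions: (COCl)2, DMF (cat.), CH2Cl2, 0 °C to rt; then 33, Et3N, DMAP, CH2Cl2, 0 °C to rt
Reagents that add atoms: oxalyl chloride, O=C(Cl)C(=O)Cl (chlorine stays only in 36)
Why: A silyl ester is converted to the acid chloride under neutral conditions and DMAP-catalysed acylation follows, with the secondary C8-OH reacting and the tertiary alpha-ketol C7-OH staying inert for steric reasons.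

Step 24
Reactants: 37 protected ester
Product: 38 berkazaphilone C
Conditions: HF·pyridine, pyridine, THF, 0 °C
Reagents that add atoms: none
Why: Buffered fluoride removes aryl silyl ethers quickly and does not disturb the ester, the alpha-ketol or the trienone.

**Compound list**

1 | (R)-lactic acid | C[C@@H](O)C(=O)O | starting material
2 | pivalaldehyde | CC(C)(C)C=O | starting material
3 | (2R,5R)-2-tert-butyl-5-methyl-1,3-dioxolan-4-one | C[C@H]1O[C@@H](C(C)(C)C)OC1=O | intermediate
4 | acrolein | C=CC=O | starting material
5 | lithium enolate of 3 | [Li+].[O-]C1=C(C)O[C@@H](C(C)(C)C)O1 | intermediate (not isolated)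
6 | lithium aldolate | [Li+].C=CC([O-])[C@]1(C)O[C@@H](C(C)(C)C)OC1=O | intermediate (not isolated)
7 | (2R,5S)-2-tert-butyl-5-[1-(TBS-oxy)prop-2-enyl]-5-methyl-1,3-dioxolan-4-one | C=CC(O[Si](C)(C)C(C)(C)C)[C@]1(C)O[C@@H](C(C)(C)C)OC1=O | intermediate
8 | (2R)-3-(TBS-oxy)-2-methylpent-4-ene-1,2-diol | C=CC(O[Si](C)(C)C(C)(C)C)[C@](C)(O)CO | intermediate
9 | (2S)-3-(TBS-oxy)-2-hydroxy-2-methylpent-4-enal | C=CC(O[Si](C)(C)C(C)(C)C)[C@](C)(O)C=O | intermediate
10 | (2S)-3-(TBS-oxy)-2-methyl-2-(TES-oxy)pent-4-enal | C=CC(O[Si](C)(C)C(C)(C)C)[C@](C)(O[Si](CC)(CC)CC)C=O | intermediate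
11 | propane-1,3-diol | OCCCO | starting material
12 | 4-methoxybenzyl chloride | COc1ccc(CCl)cc1 | starting material
13 | 3-(4-methoxybenzyloxy)propan-1-ol | COc1ccc(COCCCO)cc1 | intermediate
14 | 3-(4-methoxybenzyloxy)propanoic acid | COc1ccc(COCCC(=O)O)cc1 | intermediate
15 | (R)-4-benzyl-2-oxazolidinone | O=C1N[C@H](Cc2ccccc2)CO1 | starting material
16 | mixed pivalic anhydride of 14 | COc1ccc(COCCC(=O)OC(=O)C(C)(C)C)cc1 | intermediate (not isolated)
17 | (R)-4-benzyl-3-[3-(4-methoxybenzyloxy)propanoyl]oxazolidin-2-one | COc1ccc(COCCC(=O)N2[C@H](Cc3ccccc3)COC2=O)cc1 | intermediate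
18 | Z-dibutylboron enolate of 17 | CCCCB(CCCC)O/C(=C\COCc1ccc(OC)cc1)N1[C@H](Cc2ccccc2)COC1=O | intermediate (not isolated)
19 | Evans syn aldol adduct | C=CC(O[Si](C)(C)C(C)(C)C)[C@](C)(O[Si](CC)(CC)CC)[C@H](O)[C@H](C(=O)N1[C@H](Cc2ccccc2)COC1=O)COCc1ccc(OC)cc1 | intermediate
20 | O7/O8 acetonide imide | C=CC(O[Si](C)(C)C(C)(C)C)[C@]1(C)OC(C)(C)O[C@@H]1[C@H](C(=O)N2[C@H](Cc3ccccc3)COC2=O)COCc4ccc(OC)cc4 | intermediate
21 | C4a primary alcohol | C=CC(O[Si](C)(C)C(C)(C)C)[C@]1(C)OC(C)(C)O[C@@H]1[C@H](CO)COCc2ccc(OC)cc2 | intermediate
22 | C4a aldehyde | C=CC(O[Si](C)(C)C(C)(C)C)[C@]1(C)OC(C)(C)O[C@@H]1[C@H](C=O)COCc2ccc(OC)cc2 | intermediate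
23 | dibromoalkene PMB ether | C=CC(O[Si](C)(C)C(C)(C)C)[C@]1(C)OC(C)(C)O[C@@H]1[C@H](C=C(Br)Br)COCc2ccc(OC)cc2 | intermediate
24 | dibromoalkene C1 alcohol | C=CC(O[Si](C)(C)C(C)(C)C)[C@]1(C)OC(C)(C)O[C@@H]1[C@H](C=C(Br)Br)CO | intermediate
25 | (E)-crotonyl chloride | C/C=C/C(=O)Cl | starting material
26 | C1-O crotonate | C=CC(O[Si](C)(C)C(C)(C)C)[C@]1(C)OC(C)(C)O[C@@H]1[C@H](C=C(Br)Br)COC(=O)/C=C/C | intermediate
27 | 2-alkoxydiene dibromoalkene | C=CC(O[Si](C)(C)C(C)(C)C)[C@]1(C)OC(C)(C)O[C@@H]1[C@H](C=C(Br)Br)COC(=C)/C=C/C | intermediate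
28 | lithium acetylide | [Li+].C=CC(O[Si](C)(C)C(C)(C)C)[C@]1(C)OC(C)(C)O[C@@H]1[C@H](C#[C-])COC(=C)/C=C/C | intermediate (not isolated)
29 | terminal alkyne, C6-OTBS | C=CC(O[Si](C)(C)C(C)(C)C)[C@]1(C)OC(C)(C)O[C@@H]1[C@H](C#C)COC(=C)/C=C/C | intermediate
30 | C6 allylic alcohol | C=CC(O)[C@]1(C)OC(C)(C)O[C@@H]1[C@H](C#C)COC(=C)/C=C/C | intermediate
31 | dienyne precursor (vinyl ketone) | C=CC(=O)[C@]1(C)OC(C)(C)O[C@@H]1[C@H](C#C)COC(=C)/C=C/C | intermediate
32 | bicyclic core acetonide | C/C=C/C1=CC2=CC(=O)[C@]3(C)OC(C)(C)O[C@@H]3[C@H]2CO1 | intermediate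
33 | bicyclic core diol | C/C=C/C1=CC2=CC(=O)[C@](C)(O)[C@H](O)[C@H]2CO1 | intermediate
34 | orsellinic acid | Cc1cc(O)cc(O)c1C(=O)O | starting material
35 | TBS 2,4-bis(TBS-oxy)-6-methylbenzoate | Cc1cc(O[Si](C)(C)C(C)(C)C)cc(O[Si](C)(C)C(C)(C)C)c1C(=O)O[Si](C)(C)C(C)(C)C | intermediate
36 | 2,4-bis(TBS-oxy)-6-methylbenzoyl chloride | Cc1cc(O[Si](C)(C)C(C)(C)C)cc(O[Si](C)(C)C(C)(C)C)c1C(=O)Cl | intermediate (not isolated)
37 | bis-TBS berkazaphilone C | C/C=C/C1=CC2=CC(=O)[C@](C)(O)[C@H](OC(=O)c3c(C)cc(O[Si](C)(C)C(C)(C)C)cc3O[Si](C)(C)C(C)(C)C)[C@H]2CO1 | intermediate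
38 | berkazaphilone C | C/C=C/C1=CC2=CC(=O)[C@](C)(O)[C@H](OC(=O)c3c(C)cc(O)cc3O)[C@H]2CO1 | target

Total step count: 24. Longest linear sequence: 20 steps (steps 1-5, 9-21, 23, 24).

**Steps most likely to fail**

1. Step 20 (labelled step).
   - What may go wrong: the catalyst may be tied up by the enol ether or the alkyne. The cascade may stall after only one ring has closed. The propenyl group may be truncated by cross-metathesis. The electron-rich diene may cycloadd to the enone before metathesis starts.
   - Fallback: known reaction types only, setting out from 24 and returning at 32.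
   - n-BuLi (3.3 equiv) converts 24 to the terminal alkynol F1.
   - Ring-closing enyne metathesis of its 1,7-enyne unit with the second-generation Grubbs catalyst RuCl2(SIMes)(PCy3)(=CHPh) under ethylene closes ring A alone and gives the 1-vinylcyclohexene F2.
   - Acylation with 25 gives the crotonate F3, which holds neither alkyne nor ketone, and Cp2TiMe2 methylenates it to the alkoxydiene F4.
   - A separate enol ether-olefin ring-closing metathesis between C4H=CH2 and CH2=C3 closes ring B to the bicyclic silyl ether F5.
   - Bu4NF gives the dienol F6, and MnO2 oxidises it to 32.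

2. Step 16.
   - What may go wrong: methylenation of the conjugated ester may be slow at a temperature the reagent survives, and the 2-alkoxydiene may hydrolyse during isolation.
   - Fallback: ketal exchange and elimination in place of carbonyl olefination, setting out from 24 and returning at 27.
   - Commercial (E)-pent-3-en-2-one is ketalised (MeOSiMe3, TMSOTf cat., -78 °C) to the dimethyl ketal F7.
   - PPTS-catalysed exchange with 24, with removal of methanol, gives the mixed methyl ketal F8.
   - TMSOTf/iPr2NEt at -20 °C ionises the allylic ketal at its less hindered methoxy group, much faster than it ionises the acetonide, and deprotonation of the methyl group gives 27.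

3. Step 23.
   - What may go wrong: acyl transfer from a di-ortho-substituted benzoyl chloride to the flanked C8 hydroxyl may be slow. Prolonged exposure to base would then open the way to acyl migration to O7 or epimerisation at C8a.
   - Fallback: build the arene on the ester instead of coupling it, setting out from 33 and returning at 38.
   - Commercial 2,2,6-trimethyl-4H-1,3-dioxin-4-one is C-acetylated through its lithium dienolate (LiN(iPr)2; acetyl chloride) to the keto-dioxinone F9.
   - The dianion of F9 (LiN(iPr)2, Et2Zn) is acetylated with N-acetylimidazole to the diketo-dioxinone F10.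
   - Heating F10 with 33 in toluene at 110 °C releases an unhindered acylketene, which the C8 hydroxyl traps as the 3,5,7-trioxooctanoate F11.
   - Et3N and then mild acid bring about aldol condensation and dehydration to the orsellinate 38, without any phenol protection.

**Further compounds**

F1 | step 20 | terminal alkynol (C1-OH, C6-OTBS, acetonide) | C=CC(O[Si](C)(C)C(C)(C)C)[C@]1(C)OC(C)(C)O[C@@H]1[C@H](C#C)CO
F2 | step 20 | ring A 1-vinylcyclohexene (C4a-CH=CH2) | C=CC1=CC(O[Si](C)(C)C(C)(C)C)[C@]2(C)OC(C)(C)O[C@@H]2[C@H]1CO
F3 | step 20 | crotonate of F2 | C=CC1=CC(O[Si](C)(C)C(C)(C)C)[C@]2(C)OC(C)(C)O[C@@H]2[C@H]1COC(=O)/C=C/C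
F4 | step 20 | alkoxydiene of ring A | C=CC1=CC(O[Si](C)(C)C(C)(C)C)[C@]2(C)OC(C)(C)O[C@@H]2[C@H]1COC(=C)/C=C/C
F5 | step 20 | bicyclic silyl ether | C/C=C/C1=CC2=CC(O[Si](C)(C)C(C)(C)C)[C@]3(C)OC(C)(C)O[C@@H]3[C@H]2CO1
F6 | step 20 | bicyclic dienol | C/C=C/C1=CC2=CC(O)[C@]3(C)OC(C)(C)O[C@@H]3[C@H]2CO1
F7 | step 16 | (E)-4,4-dimethoxypent-2-ene | C/C=C/C(C)(OC)OC
F8 | step 16 | mixed methyl ketal of 24 | C=CC(O[Si](C)(C)C(C)(C)C)[C@]1(C)OC(C)(C)O[C@@H]1[C@H](C=C(Br)Br)COC(C)(OC)/C=C/C
F9 | step 23 | 2,2-dimethyl-6-(2-oxopropyl)-4H-1,3-dioxin-4-one | CC(=O)CC1=CC(=O)OC(C)(C)O1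
F10 | step 23 | 2,2-dimethyl-6-(2,4-dioxopentyl)-4H-1,3-dioxin-4-one | CC(=O)CC(=O)CC1=CC(=O)OC(C)(C)O1
F11 | step 23 | C8-O 3,5,7-trioxooctanoate of 33 | C/C=C/C1=CC2=CC(=O)[C@](C)(O)[C@H](OC(=O)CC(=O)CC(=O)CC(C)=O)[C@H]2CO1
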